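In a one-step world, D + Q → Z + L, each Q spent gives one Z, so beta would climb towards 0.44 M of Z. It levels near 0.203 M, which is less than that, so something else spends Q.

| setting | beta | zeta | delta | oak | alder |
|---|---|---|---|---|---|
| D | 0.47 M (in portions, 4) | 0.49 M (in portions, 4) | 0.68 M (in portions, 4) | 0.60 M | 0.44 M (in portions, 4) |
| Q | 0.44 M | 0.44 M | 0.44 M | 0.440 M | 0.440 M |
| temperature | 10 °C | 32 °C | 10 °C | 0 °C | 40 °C |
| remark | run made earlier; portions every 25 min | run made earlier; portions every 25 min | run made earlier; portions every 25 min | everything together at the start | the portions of D follow each other after 25 min, the first at the start |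
| time |  |  |  | 8.0 h | 8.0 h |

| run | time / h | Z / % |
|---|---|---|
| beta | 3.00 | 29.4 |
| beta | 6.00 | 37.9 |
| beta | 12.0 | 41.3 |
| beta | 40.0 | 43.2 |
| zeta | 0.667 | 12.3 |
| zeta | 1.33 | 16.7 |
| zeta | 3.00 | 22.8 |
| zeta | 8.00 | 19.7 |
| delta | 4.00 | 29.1 |
| delta | 12.0 | 36.3 |
| delta | 20.0 | 36.2 |
| delta | 40.0 | 34.1 |

(scatter of a reading: 1 percentage point)

* the winner by amount of Z, in percent of the D charged; "neither" if no more than 2 percentage points parts them (oak / alder / neither)
* how much Z is there at the end, in percent of the D charged: oak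
* how much Z is there at the end, in percent of the D charged: alder

I take the second spender to be 2 Q → E, although the yields alone do not tell it from Q → J. Q then falls at kZ·cD·cQ + 2·kE·cQ·cQ, and the two terms are equal at the level c* = kZ·cD/(2·kE). Dividing the rate of Z by that of Q gives dcZ/dcQ = −c*/(c* + cQ). With cD held, this integrates to cZ = c*·ln((c* + cQ,start)/(c* + cQ)). Once Q has gone, the share of Q that became Z is ln(1 + x)/x, with x = cQ,start/c*.

Now I read the runs in turn. Beta's last reading gives a share of 0.461, which x = 3 meets with 0.462, so c* is 0.147 M. Delta's highest reading gives 0.561, and x = 2 gives 0.549, so c* is 0.220 M. Per D charged these are 0.312 and 0.324, which lie close together, so I let c* grow in step with D. I carry beta's value as my selectivity factor w, the level c* per unit of D charged at 10 °C, read from a run fed in portions and carrying that run's scatter.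

Zeta's highest reading gives a share of 0.254, and x = 9 gives 0.256, so w there is 0.0998. Drawing ln w straight against temperature through beta and zeta, I get c* = 0.314 M for oak and 0.0290 M for alder. The plateaus are then 45.9% for oak and 18.3% for alder. Oak is colder than beta, whose readings still rose after 6.00 h, so I expect oak to stand below its plateau at 8.0 h.

The forecast says oak, with 41% for oak and 14% for alder, holding that “heat favours the loss strongly”.

Oak ends at 39.7% and alder at 15.9%, so oak wins.

    D + Q → Z + L (k = 0.00190 M⁻¹ s⁻¹, Ea = 52.0 kJ mol⁻¹)
    2 Q → E (k = 0.00390 M⁻¹ s⁻¹, Ea = 76.0 kJ mol⁻¹)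
    Q → J (k = 1.10 × 10⁻⁷ s⁻¹, Ea = 128 kJ mol⁻¹)
    Q + Z → G (k = 5.80 × 10⁻⁴ M⁻¹ s⁻¹, Ea = 82.0 kJ mol⁻¹)
    (constants at 40 °C)

Oak still holds 16% of its Q at 8.00 h, and the rule with w gives 35.4% of Z from that. The neighbour of oak with 1.1 M of Q keeps 12.5% of its Q; the same c* gives 59.8%, and that flask holds 62.8%.

(The data come from a simulation from invented constants; noise was put on by code.)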